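## Retrosynthetic overview

1. **Feature.** Pyranone rings C and C'' are joined by the chain C4(=O)–C3–C3''–C4''(=O), flanked by the oxygen-bearing benzylic carbons C2 and C2''. This unit is a succinic acid with two aryl(hydroxy)methyl arms. Each hydroxyl can lactonize on the far carboxyl, and the resulting cis-fused 2,6-diaryl-3,7-dioxabicyclo[3.3.0]octane-4,8-dione can only exist with the like (3R,3''R) pair at its ring fusion.
2. **Last cuts.** One benzyl ether is removed at the end. Before that, O1–C2 and O1''–C2'' are cut, so rings C and C'' close together, with inversion at C2 and C2'', from an open diol-diketone.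
3. **Key cut.** C4–C4a and C4''–C4a'' are cut at once. This leads to the enantiopure exo,exo-dilactone and two equivalents of a metallated phloroglucinol tris(methoxymethyl) ether.
4. **Dilactone.** It comes from mono-tert-butyl succinate by two successive Evans syn aldols, first with 4-methoxybenzaldehyde and then with 4-(benzyloxy)benzaldehyde. Each aldol runs under an (R)-4-benzyloxazolidinone that is expelled on lactonization.
5. **Ring order.** Lactone C4–O–C2'' forms in step 6 and lactone C4''–O–C2 in step 7. Both are opened in step 9, and pyranones C and C'' close in step 10. All benzene rings are bought.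

Key step: step 9

Remark: the central carbons carry their target locants in all intermediates (C2, C3, C4 on the 4-methoxyphenyl side; C2'', C3'', C4'' on the other side), and the key-step product is drawn as the open diol-diketone although it may rest partly as its lactols, which converge in the following step.

## Route

Step 1
Reactants: 1 4-tert-butoxy-4-oxobutanoic acid (mono-tert-butyl succinate); 2 (R)-4-benzyl-1,3-oxazolidin-2-one
Product: 4 tert-butyl 4-[(4R)-4-benzyl-2-oxo-1,3-oxazolidin-3-yl]-4-oxobutanoate, via mixed pivalic anhydride 3 (not isolated)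
Conditions: PivCl, Et3N, THF, −20 °C; then LiCl, 2, −20 °C → rt
Reagents that add atoms: none
Why: Mixed-anhydride N-acylation of an Evans oxazolidinone: the tert-butyl group of the pivaloyl half shields its carbonyl, so the LiCl/Et3N-activated carbamate nitrogen should attack only the succinyl carbonyl, and no stereocentre is formed.

Step 2
Reactants: 4 imide; 5 4-methoxybenzaldehyde
Product: 7 tert-butyl (3R,4R)-3-[(4R)-4-benzyl-2-oxo-1,3-oxazolidine-3-carbonyl]-4-hydroxy-4-(4-methoxyphenyl)butanoate, via Z boron enolate 6 (not isolated)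
Conditions: Bu2BOTf (1.2 equiv), iPr2NEt, CH2Cl2, 0 °C; 5, −78 → 0 °C; pH 7 buffer, MeOH, 30% H2O2, 0 °C
Reagents that add atoms: none
Why: Evans syn aldol: soft enolization gives the Z boron enolate 6, which should add to the aldehyde through a chair Zimmerman–Traxler transition state on the face remote from the benzyl group of the (R)-auxiliary and so set C3 (R) and C2 (R), while the bulk of the tert-butyl ester holds back lactonization of the new hydroxyl.

Step 3
Reactants: 7 syn aldol
Product: 8 tert-butyl (3R,4R)-3-[(4R)-4-benzyl-2-oxo-1,3-oxazolidine-3-carbonyl]-4-(tert-butyldimethylsilyloxy)-4-(4-methoxyphenyl)butanoate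
Conditions: TBSOTf (1.3 equiv), 2,6-lutidine, CH2Cl2, −78 → 0 °C
Reagents that add atoms: tert-butyldimethylsilyl triflate (TBSOTf), CC(C)(C)[Si](C)(C)OS(=O)(=O)C(F)(F)F
Why: Silylation of a secondary alcohol by a silyl triflate under lutidine buffering is fast at low temperature, leaves imide and tert-butyl ester alone, and shuts off lactonization and retro-aldol cleavage in the steps that follow.

Step 4
Reactants: 8 silyl ether
Product: 10 (3R,4R)-3-[(4R)-4-benzyl-2-oxo-1,3-oxazolidine-3-carbonyl]-4-(tert-butyldimethylsilyloxy)-4-(4-methoxyphenyl)butanoic acid, via trimethylsilyl ester 9 (not isolated)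
Conditions: TMSOTf (3 equiv), 2,6-lutidine (4.5 equiv), CH2Cl2, 0 °C → rt; then pH 6 phosphate buffer
Reagents that add atoms: none
Why: Silyl-triflate-mediated tert-butyl ester cleavage: TMSOTf silylates the ester carbonyl, isobutene leaves, lutidine binds the acid so that the ionizable p-methoxybenzylic silyl ether never meets a free protic acid, and the labile trimethylsilyl ester 9 is hydrolysed on work-up.

Step 5
Reactants: 10 acid; 2 (R)-4-benzyl-1,3-oxazolidin-2-one
Product: 12 (2R)-1,4-bis[(4R)-4-benzyl-2-oxo-1,3-oxazolidin-3-yl]-2-[(R)-(tert-butyldimethylsilyloxy)(4-methoxyphenyl)methyl]butane-1,4-dione, via mixed pivalic anhydride 11 (not isolated)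
Conditions: PivCl, Et3N, THF, −20 °C; then LiCl, 2, −20 °C → rt
Reagents that add atoms: none
Why: Same mixed-anhydride N-acylation as in step 1, and because both acyl termini end on the same (R)-auxiliary any acyl shuffling through a transient cyclic anhydride converges on the one bis-imide.

Step 6
Reactants: 12 bis-imide; 13 4-(benzyloxy)benzaldehyde
Product: 16 (4R)-4-benzyl-3-{[(2R,3R,4R)-2-[4-(benzyloxy)phenyl]-4-[(R)-(tert-butyldimethylsilyloxy)(4-methoxyphenyl)methyl]-5-oxooxolan-3-yl]carbonyl}-1,3-oxazolidin-2-one, via Z boron enolate 14 (not isolated), via open aldol adduct 15 (not isolated)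
Conditions: Bu2BOTf (1.5 equiv), iPr2NEt, CH2Cl2, 0 °C; 13, −78 → 0 °C; pH 7 buffer, MeOH, 30% H2O2, 0 °C; then DMAP (cat.), CH2Cl2, rt
Reagents that add atoms: none
Why: Second Evans syn aldol followed by acyl-transfer lactonization: only the imide that still has an α-CH2 group can be enolized by Bu2BOTf/iPr2NEt, its (R)-auxiliary should steer the chair transition state to C3'' (R) and C2'' (R), and the freed C2'' hydroxyl then attacks the γ-placed C4 imide carbonyl and expels the first auxiliary.

Step 7
Reactants: 16 lactone imide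
Product: 18 (1R,2R,5R,6R)-6-[4-(benzyloxy)phenyl]-2-(4-methoxyphenyl)-3,7-dioxabicyclo[3.3.0]octane-4,8-dione (cis-fused; both aryl groups exo), via hydroxy lactone imide 17 (not isolated)
Conditions: HF·pyridine, pyridine–THF, 0 °C → rt; then DMAP (cat.), CH2Cl2, rt
Reagents that add atoms: none
Why: Fluoride desilylation frees the C2 hydroxyl, which sits cis to the C4'' imide on the first lactone ring and should displace the second auxiliary by 5-exo-trig lactonization, giving the cis-fused bicycle with both aryl groups on the convex face as fixed by the two syn aldols and without touching a stereocentre.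

Step 8
Reactants: 19 phloroglucinol
Product: 20 1,3,5-tris(methoxymethoxy)benzene
Conditions: MOMCl (4 equiv), iPr2NEt (5 equiv), CH2Cl2–DMF, 0 °C → rt
Reagents that add atoms: chloromethyl methyl ether (MOMCl), COCCl
Why: Threefold O-alkylation of the phenol by an α-chloro ether (Williamson-type etherification) under amine base, which favours O- over C-alkylation of phloroglucinol.

Step 9
Reactants: 18 dilactone; 20 1,3,5-tris(methoxymethoxy)benzene (2.6 equiv)
Product: 23 (2R,3R)-2-[(R)-[4-(benzyloxy)phenyl](hydroxy)methyl]-3-[(R)-hydroxy(4-methoxyphenyl)methyl]-1,4-bis[2,4,6-tris(methoxymethoxy)phenyl]butane-1,4-dione, via aryllithium 21 (not isolated), via arylcerium dichloride 22 (not isolated)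
Conditions: 20, n-BuLi (2.5 equiv), THF, 0 °C, 1 h; anhydrous CeCl3 (2.7 equiv), THF, −78 °C, 1 h; 18 in THF, −78 °C, 3 h; AcOH/THF at −78 °C, then aq NH4Cl
Reagents that add atoms: none
Why: Directed ortho-lithiation of 20 between two methoxymethoxy groups gives 21, CeCl3 turns it into the much less basic and strongly oxophilic arylcerium 22, and one aryl group adds from the open convex face to each lactone carbonyl of 18, which forms C4–C4a and C4''–C4a''. The closest known reaction type is the single addition of aryllithium or arylcerium reagents to lactones to give lactols or hydroxy ketones, as practised with 2,4,6-trialkoxyphenyl nucleophiles on sugar lactones. No ring is closed: the two lactone rings persist as cerium hemiketal alkoxides at −78 °C and open only after the cold acetic acid quench, which frees the hydroxyl groups at C2 and C2''. No stereocentre is created, and C2, C3, C3'' and C2'' keep the R configuration of 18 because no bond to them is touched. The step needs one addition per carbonyl, secured by the persistence of the tetrahedral intermediates and by the two ortho substituents that shield and twist each aryl ketone once it forms, and it needs addition rather than deprotonation at C3 and C3'', secured by the low basicity of the trivalent cerium reagent. The cold protic quench also keeps a free β-alkoxide from coexisting with a new ketone, which closes the retro-aldol channel.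

Step 10
Reactants: 23 diol-diketone
Product: 25 (2S,3R,2''S,3''R)-4'''-benzyloxy-5,7,5'',7''-tetrahydroxy-4'-methoxy-3,3''-biflavanone, via hexaphenol diol 24 (not isolated)
Conditions: 3 M aq HCl, MeOH–THF (3:1), 0.01 M, 45 °C
Reagents that add atoms: none
Why: Acid methanolysis strips the six acetal groups, and the p-alkoxybenzylic alcohols at C2 and C2'' then ionize and are captured by the neighbouring ortho phenols in two six-ring cyclodehydrations (the acid route from 2'-hydroxy-β-hydroxydihydrochalcones to flavanones), attack anti to the C3 or C3'' substituent being the same as inversion of the R carbinols, so that aryl and C3 substituent end trans-diequatorial and C2 and C2'' become S under control of the untouched C3 and C3''.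

Step 11
Reactants: 25 benzyl ether
Product: 26 (2S,3R,2''S,3''R)-5,7,5'',7'',4'''-pentahydroxy-4'-methoxy-3,3''-biflavanone (CNP0196568.1)
Conditions: H2 (1 atm), Pd/C (10 wt %), EtOAc–MeOH, rt
Reagents that add atoms: none
Why: Catalytic hydrogenolysis should cleave only the O-benzyl ether, since the hydrogen-bonded aryl ketones and the cyclic C2–O bonds of flavanones tolerate these neutral conditions, and no stereocentre is touched.

## Compound list

1 | 4-tert-butoxy-4-oxobutanoic acid | CC(C)(C)OC(=O)CCC(=O)O | starting material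
2 | (R)-4-benzyl-1,3-oxazolidin-2-one | O=C1N[C@H](Cc2ccccc2)CO1 | starting material
3 | mixed pivalic anhydride of 1 | CC(C)(C)OC(=O)CCC(=O)OC(=O)C(C)(C)C | intermediate
4 | tert-butyl 4-[(4R)-4-benzyl-2-oxo-1,3-oxazolidin-3-yl]-4-oxobutanoate | CC(C)(C)OC(=O)CCC(=O)N1[C@H](Cc2ccccc2)COC1=O | intermediate
5 | 4-methoxybenzaldehyde | COc1ccc(C=O)cc1 | starting material
6 | Z dibutylboron enolate of 4 | CCCCB(CCCC)O/C(=C\CC(=O)OC(C)(C)C)N1[C@H](Cc2ccccc2)COC1=O | intermediate
7 | syn aldol (C2 R, C3 R), tert-butyl ester, free hydroxyl | COc1ccc([C@H](O)[C@@H](CC(=O)OC(C)(C)C)C(=O)N2[C@H](Cc3ccccc3)COC2=O)cc1 | intermediate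
8 | TBS ether of 7 | COc1ccc([C@H](O[Si](C)(C)C(C)(C)C)[C@@H](CC(=O)OC(C)(C)C)C(=O)N2[C@H](Cc3ccccc3)COC2=O)cc1 | intermediate
9 | trimethylsilyl ester corresponding to 8 | COc1ccc([C@H](O[Si](C)(C)C(C)(C)C)[C@@H](CC(=O)O[Si](C)(C)C)C(=O)N2[C@H](Cc3ccccc3)COC2=O)cc1 | intermediate
10 | carboxylic acid corresponding to 8 | COc1ccc([C@H](O[Si](C)(C)C(C)(C)C)[C@@H](CC(=O)O)C(=O)N2[C@H](Cc3ccccc3)COC2=O)cc1 | intermediate
11 | mixed pivalic anhydride of 10 | COc1ccc([C@H](O[Si](C)(C)C(C)(C)C)[C@@H](CC(=O)OC(=O)C(C)(C)C)C(=O)N2[C@H](Cc3ccccc3)COC2=O)cc1 | intermediate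
12 | bis-imide (C2 R, C3 R) | COc1ccc([C@H](O[Si](C)(C)C(C)(C)C)[C@@H](CC(=O)N2[C@H](Cc3ccccc3)COC2=O)C(=O)N2[C@H](Cc3ccccc3)COC2=O)cc1 | intermediate
13 | 4-(benzyloxy)benzaldehyde | O=Cc1ccc(OCc2ccccc2)cc1 | starting material
14 | Z dibutylboron enolate of 12 at C3''=C4'' | COc1ccc([C@H](O[Si](C)(C)C(C)(C)C)[C@@H](/C=C(\OB(CCCC)CCCC)N2[C@H](Cc3ccccc3)COC2=O)C(=O)N2[C@H](Cc3ccccc3)COC2=O)cc1 | intermediate
15 | open bis-imide aldol adduct (C2, C3, C3'', C2'' all R) | COc1ccc([C@H](O[Si](C)(C)C(C)(C)C)[C@H](C(=O)N2[C@H](Cc3ccccc3)COC2=O)[C@@H](C(=O)N2[C@H](Cc3ccccc3)COC2=O)[C@@H](O)c2ccc(OCc3ccccc3)cc2)cc1 | intermediate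
16 | lactone imide (lactone C4–O–C2''; imide at C4''; TBS ether at C2) | O=C1O[C@@H](c2ccc(OCc3ccccc3)cc2)[C@H](C(=O)N2[C@H](Cc3ccccc3)COC2=O)[C@@H]1[C@@H](O[Si](C)(C)C(C)(C)C)c1ccc(OC)cc1 | intermediate
17 | hydroxy lactone imide (16 without silyl group) | O=C1O[C@@H](c2ccc(OCc3ccccc3)cc2)[C@H](C(=O)N2[C@H](Cc3ccccc3)COC2=O)[C@@H]1[C@@H](O)c1ccc(OC)cc1 | intermediate
18 | (1R,2R,5R,6R)-6-[4-(benzyloxy)phenyl]-2-(4-methoxyphenyl)-3,7-dioxabicyclo[3.3.0]octane-4,8-dione | O=C1O[C@@H](c2ccc(OCc3ccccc3)cc2)[C@@H]2C(=O)O[C@@H](c3ccc(OC)cc3)[C@H]12 | intermediate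
19 | phloroglucinol | Oc1cc(O)cc(O)c1 | starting material
20 | 1,3,5-tris(methoxymethoxy)benzene | COCOc1cc(OCOC)cc(OCOC)c1 | intermediate
21 | 2,4,6-tris(methoxymethoxy)phenyllithium | [Li]c1c(OCOC)cc(OCOC)cc1OCOC | intermediate
22 | 2,4,6-tris(methoxymethoxy)phenylcerium dichloride | Cl[Ce](Cl)c1c(OCOC)cc(OCOC)cc1OCOC | intermediate
23 | open diol-diketone, hexa-MOM (C2, C3, C3'', C2'' all R) | COc1ccc([C@H](O)[C@H](C(=O)c2c(OCOC)cc(OCOC)cc2OCOC)[C@@H](C(=O)c2c(OCOC)cc(OCOC)cc2OCOC)[C@@H](O)c2ccc(OCc3ccccc3)cc2)cc1 | intermediate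
24 | hexaphenol diol-diketone (C2, C3, C3'', C2'' all R) | COc1ccc([C@H](O)[C@H](C(=O)c2c(O)cc(O)cc2O)[C@@H](C(=O)c2c(O)cc(O)cc2O)[C@@H](O)c2ccc(OCc3ccccc3)cc2)cc1 | intermediate
25 | (2S,3R,2''S,3''R)-4'''-benzyloxy-5,7,5'',7''-tetrahydroxy-4'-methoxy-3,3''-biflavanone | COc1ccc([C@H]2Oc3cc(O)cc(O)c3C(=O)[C@@H]2[C@H]2C(=O)c3c(O)cc(O)cc3O[C@@H]2c2ccc(OCc3ccccc3)cc2)cc1 | intermediate
26 | (2S,3R,2''S,3''R)-5,7,5'',7'',4'''-pentahydroxy-4'-methoxy-3,3''-biflavanone | COc1ccc([C@H]2Oc3cc(O)cc(O)c3C(=O)[C@@H]2[C@H]2C(=O)c3c(O)cc(O)cc3O[C@@H]2c2ccc(O)cc2)cc1 | target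

## Step count and weak points

Total step count: 11. Longest linear sequence: 10 (steps 1–7, then 9–11); step 8 is a one-step branch.

**Step 9 (key step).**
- The bulky aryl nucleophile may deprotonate C3 or C3'' instead of adding, which triggers β-elimination of the lactone carboxylate.
- The hemiketal alkoxides may collapse before the quench, so that a free β-alkoxide beside a new ketone fragments by retro-aldol cleavage.
- Addition may stall after the first lactone.

The fallback makes the same two bonds stepwise on an opened and protected chain.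
- It sets out from 18. MeNH(OMe)·HCl/AlMe3 in CH2Cl2 opens both lactones to the bis(N-methoxy-N-methylamide) diol F1.
- TESOTf/2,6-lutidine caps both carbinols at once, before relactonization can set in, and gives the bis(triethylsilyl) ether F2.
- Aryllithium 21, made from 20 as in step 9 but without cerium, adds to both chelating amides in THF at −78 → 0 °C and gives the bis-silylated diketone F3.
- HF·pyridine removes the silyl groups, and the route is rejoined at 23.

**Step 10.**
- Loss of H3 or H3'' from the benzylic cation, or from a lactol-derived oxocarbenium ion, would flatten C3 or C3'', and re-closure would then scramble the configuration.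
- Paal–Knorr type dehydration of the 1,4-diketone is possible.
- The cation may be captured by the other carbinol oxygen, which competes with pyranone closure.

The fallback separates deprotection from ring closure and closes by SN2.
- It sets out from 23. TMSOTf/2,2'-bipyridyl in CH2Cl2 at 0 °C, followed by water, removes the acetals under nearly neutral conditions, so that the hexaphenol diol 24 is isolated.
- PPh3/DIAD in THF at high dilution and 0 °C then closes both rings by intramolecular Mitsunobu etherification, with inversion (R to S) at C2 and C2''.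
- The route is rejoined at 25.

**Step 6.**
- The boron enolate carries a very large substituent at C3, so addition to the electron-rich aldehyde may be slow.
- The resident C3 centre may oppose the auxiliary, which would erode facial selectivity at C3''.

The fallback uses substrate control in a ring that holds both carbonyls. There, attack anti to the C3 arm gives exactly the like (3R,3''R) relation.
- It sets out from 10. LiOH/H2O2 in THF–H2O removes the auxiliary and gives the substituted succinic acid F4.
- DCC in CH2Cl2 closes the cyclic anhydride F5.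
- ZnCl2/Et3N in CH2Cl2 with 13 brings about the Fittig–Perkin type aldol–lactonization at the less hindered CH2, trans to the C3 arm. The aldolate opens the anhydride at the far carbonyl C4, and this gives the lactone acid F6.
- HF·pyridine frees the hydroxy lactone acid F7.
- EDC·HCl/DMAP closes the second lactone, and the route is rejoined at 18.

## Further compounds

F1 | step 9 | bis(N-methoxy-N-methylamide) diol (C2, C3, C3'', C2'' all R) | COc1ccc([C@H](O)[C@H](C(=O)N(C)OC)[C@@H](C(=O)N(C)OC)[C@@H](O)c2ccc(OCc3ccccc3)cc2)cc1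
F2 | step 9 | bis(triethylsilyl) ether of F1 | COc1ccc([C@H](O[Si](CC)(CC)CC)[C@H](C(=O)N(C)OC)[C@@H](C(=O)N(C)OC)[C@@H](O[Si](CC)(CC)CC)c2ccc(OCc3ccccc3)cc2)cc1
F3 | step 9 | bis(triethylsilyl) ether of 23 | COc1ccc([C@H](O[Si](CC)(CC)CC)[C@H](C(=O)c2c(OCOC)cc(OCOC)cc2OCOC)[C@@H](C(=O)c2c(OCOC)cc(OCOC)cc2OCOC)[C@@H](O[Si](CC)(CC)CC)c2ccc(OCc3ccccc3)cc2)cc1
F0 | step 10 | none | none
F4 | step 6 | (2R)-2-[(R)-(tert-butyldimethylsilyloxy)(4-methoxyphenyl)methyl]butanedioic acid | COc1ccc([C@H](O[Si](C)(C)C(C)(C)C)[C@@H](CC(=O)O)C(=O)O)cc1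
F5 | step 6 | cyclic anhydride of F4 | COc1ccc([C@H](O[Si](C)(C)C(C)(C)C)[C@H]2CC(=O)OC2=O)cc1
F6 | step 6 | lactone acid (16 with CO2H in place of the imide) | O=C1O[C@@H](c2ccc(OCc3ccccc3)cc2)[C@H](C(=O)O)[C@@H]1[C@@H](O[Si](C)(C)C(C)(C)C)c1ccc(OC)cc1
F7 | step 6 | hydroxy lactone acid (F6 without silyl group) | O=C1O[C@@H](c2ccc(OCc3ccccc3)cc2)[C@H](C(=O)O)[C@@H]1[C@@H](O)c1ccc(OC)cc1
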